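**Retrosynthetic overview**
1. Glicophenone comes from global desilylation of its tetra-TIPS ether, which comes from O-methylation of the corresponding ring-B phenol.
2. Key disconnection: the ring-B aryl–CH2 bond, made by an anodic C–H/C–H coupling inside a silyl bis-ether in which the ring-B phenol oxygen and the enol oxygen of the acetophenone sit on one iPr2Si.
3. Enabling feature: the oxygen on C-2 of the benzyl ring (the later methoxy oxygen) is ortho to the carbon that bonds and 1,4 to the ketone oxygen (O–C(ar)=C(ar)–CH2–C=O). Ring B is thus the enol half of a masked 1,4-dicarbonyl, the two ortho carbons of that oxygen are exactly the prenyl- and the phenacyl-bearing ones, and the methyl ketone has one enolisable site.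
4. The tethered precursor comes from a 2-prenyl-3,5-disilyloxyphenol, a protected 2',4'-dihydroxyacetophenone and iPr2Si(OTf)2; the phenol comes from phloroglucinol by bis-silylation, O-tert-prenylation and aromatic Claisen rearrangement anchored on the same oxygen.
5. Ring order: both benzene rings are bought; the only ring formed is a transient seven-membered silicon-containing ring in the key step, opened again in the same operation.

Key step: step 6

Remark on the chemistry: the target has no stereogenic element (it is achiral), so the route needs no stereocontrol and delivers the single structure drawn.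

**Step 1**
Reactants: 1 phloroglucinol; 2 chlorotriisopropylsilane
Product: 3 3,5-bis(triisopropylsilyloxy)phenol
Conditions: TIPSCl (2.0 equiv), imidazole, DMF, 0 °C to rt; chromatographic separation from mono- and tris-silyl ethers
Reagents that add atoms: chlorotriisopropylsilane, CC(C)[Si](Cl)(C(C)C)C(C)C
Why: O-silylation of a phenol with a silyl chloride and imidazole is O-selective (no C-alkylation of the phloroglucinol nucleus), and limiting the reagent to two equivalents should leave one hydroxyl free on the symmetric ring, where it does not matter which one.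

**Step 2**
Reactants: 3 3,5-bis(triisopropylsilyloxy)phenol; 4 tert-butyl 2-methylbut-3-en-2-yl carbonate
Product: 5 1-(2-methylbut-3-en-2-yloxy)-3,5-bis(triisopropylsilyloxy)benzene
Conditions: Pd(PPh3)4 (cat.), 4 Å MS, THF, 0 °C
Reagents that add atoms: tert-butyl 2-methylbut-3-en-2-yl carbonate, CC(C)(C)OC(=O)OC(C)(C)C=C
Why: Tsuji–Trost O-allylation of a phenol with a tertiary allylic carbonate should give the branched 1,1-dimethylallyl ether under kinetic control at low temperature, the carbonate supplying its own base by decarboxylation.

**Step 3**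
Reactants: 5 1-(2-methylbut-3-en-2-yloxy)-3,5-bis(triisopropylsilyloxy)benzene
Product: 6 2-(3-methylbut-2-en-1-yl)-3,5-bis(triisopropylsilyloxy)phenol
Conditions: N,N-diethylaniline, 120 °C
Reagents that add atoms: none
Why: aromatic Claisen rearrangement ([3,3]) of the 1,1-dimethylallyl aryl ether transfers the group with allylic inversion as a linear prenyl group to one of the two equivalent ortho carbons and regenerates the phenol next to it, so the prenyl group is placed by the same oxygen that later anchors the tether.

**Step 4**
Reactants: 7 2',4'-dihydroxyacetophenone; 8 triisopropylsilyl trifluoromethanesulfonate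
Product: 9 1-[2,4-bis(triisopropylsilyloxy)phenyl]ethan-1-one
Conditions: TIPSOTf (2.3 equiv), 2,6-lutidine, CH2Cl2, 0 °C to rt
Reagents that add atoms: triisopropylsilyl trifluoromethanesulfonate, CC(C)[Si](OS(=O)(=O)C(F)(F)F)(C(C)C)C(C)C
Why: silyl triflate with 2,6-lutidine silylates both phenols, including the hydrogen-bonded ortho hydroxyl, while this weak hindered base should not enolise the methyl ketone.

**Step 5**
Reactants: 6 2-(3-methylbut-2-en-1-yl)-3,5-bis(triisopropylsilyloxy)phenol; 9 1-[2,4-bis(triisopropylsilyloxy)phenyl]ethan-1-one; 10 diisopropylsilyl bis(trifluoromethanesulfonate)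
Product: 12 {1-[2,4-bis(triisopropylsilyloxy)phenyl]ethenyloxy}diisopropyl[2-(3-methylbut-2-en-1-yl)-3,5-bis(triisopropylsilyloxy)phenoxy]silane, via aryloxysilyl triflate 11 (not isolated)
Conditions: 10 (1.05 equiv), Et3N, CH2Cl2, −78 °C, slow addition of 6; then 9, Et3N, −78 °C to rt; filtration through Et3N-deactivated silica
Reagents that add atoms: diisopropylsilyl bis(trifluoromethanesulfonate), CC(C)[Si](OS(=O)(=O)C(F)(F)F)(OS(=O)(=O)C(F)(F)F)C(C)C
Why: stepwise substitution at a silyl bis-triflate is the standard assembly of unsymmetrical silylene tethers, the hindered phenol displacing the first triflate at low temperature and the remaining silyl triflate with Et3N effecting soft enolisation (silyl enol ether formation) of the methyl ketone, which can enolise in one direction only.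

**Step 6**
Reactants: 12 {1-[2,4-bis(triisopropylsilyloxy)phenyl]ethenyloxy}diisopropyl[2-(3-methylbut-2-en-1-yl)-3,5-bis(triisopropylsilyloxy)phenoxy]silane
Product: 14 1-[2,4-bis(triisopropylsilyloxy)phenyl]-2-[2-hydroxy-3-(3-methylbut-2-en-1-yl)-4,6-bis(triisopropylsilyloxy)phenyl]ethan-1-one, via methoxysilyl ether 13 (not isolated)
Conditions: RVC anode, Pt cathode, undivided cell, constant current (ca. 2.2 F/mol), Et4NOTs (0.1 M), 2,6-lutidine, MeOH/CH2Cl2 1:4, 0.02 M, rt; then HF·pyridine, pyridine, THF, 0 °C
Reagents that add atoms: none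
Why: Proposed new method: anodic one-electron oxidation of the electron-rich aryl silyl enol ether in 12 should give a radical cation whose CH2 terminus is attacked by the only free ortho carbon of the silicon-bound ring-B phenol (ring B acting as an enol), and after loss of the aryl proton and a second electron the silyloxycarbenium ion is desilylated by methanol to the ketone, so that two C–H bonds become the central aryl–CH2 bond while hydrogen is evolved at the cathode. The closest known reaction types are the oxidative (ceric ammonium nitrate or anodic) coupling of silicon-tethered bis-enol ethers to 1,4-diketones and the intramolecular anodic coupling of enol ethers with electron-rich arenes in methanol/2,6-lutidine media. The only ring closed is the transient benzo-fused seven-membered C–C–O–Si–O–C–C ring, formed by 7-endo-trig attack of the arene on the enol ether and opened in the same operation when methanol and then HF·pyridine release silicon; no stereocentre is created. Site selectivity on ring B is secured by the tether, because the anchoring oxygen has only one unsubstituted ortho carbon (the other carries the prenyl group) and the remaining ring C–H lies para to it, out of reach and shielded by two OTIPS groups. Chemoselectivity rests on the enol ether being the most easily oxidised group (the prenyl alkene and the silyloxy arene are expected to need a clearly higher potential), on the product being an aryl ketone that is harder to oxidise than 12, and on the intramolecular setting at high dilution suppressing enol–enol homocoupling. The HF·pyridine work-up should cleave only the dialkoxysilane residue on the ring-B oxygen, which is far more fluorophilic than the four aryl TIPS ethers, and so frees exactly the oxygen that has to be methylated.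

**Step 7**
Reactants: 14 1-[2,4-bis(triisopropylsilyloxy)phenyl]-2-[2-hydroxy-3-(3-methylbut-2-en-1-yl)-4,6-bis(triisopropylsilyloxy)phenyl]ethan-1-one; 15 iodomethane
Product: 16 1-[2,4-bis(triisopropylsilyloxy)phenyl]-2-[2-methoxy-3-(3-methylbut-2-en-1-yl)-4,6-bis(triisopropylsilyloxy)phenyl]ethan-1-one
Conditions: MeI (3 equiv), K2CO3, acetone, 40 °C
Reagents that add atoms: iodomethane, CI
Why: Williamson etherification of the only free hydroxyl, where carbonate in an aprotic solvent should form the phenoxide but not the ketone enolate and should leave the aryl silyl ethers intact.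

**Step 8**
Reactants: 16 1-[2,4-bis(triisopropylsilyloxy)phenyl]-2-[2-methoxy-3-(3-methylbut-2-en-1-yl)-4,6-bis(triisopropylsilyloxy)phenyl]ethan-1-one
Product: 17 glicophenone, 1-(2,4-dihydroxyphenyl)-2-[4,6-dihydroxy-2-methoxy-3-(3-methylbut-2-en-1-yl)phenyl]ethan-1-one
Conditions: TBAF (4.4 equiv), AcOH (4.4 equiv), degassed THF, 0 °C to rt
Reagents that add atoms: none
Why: fluoride-mediated cleavage of the four aryl silyl ethers under acetic acid buffering avoids both strong base (polyphenolate oxidation) and strong acid (cyclodehydration of the 2-hydroxybenzyl ketone to a 2-arylbenzofuran, chroman formation from the ortho-prenylphenol).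

**Compound list**
1 | phloroglucinol | Oc1cc(O)cc(O)c1 | starting material
2 | chlorotriisopropylsilane | CC(C)[Si](Cl)(C(C)C)C(C)C | starting material
3 | 3,5-bis(triisopropylsilyloxy)phenol | Oc1cc(O[Si](C(C)C)(C(C)C)C(C)C)cc(O[Si](C(C)C)(C(C)C)C(C)C)c1 | intermediate
4 | tert-butyl 2-methylbut-3-en-2-yl carbonate | CC(C)(C)OC(=O)OC(C)(C)C=C | starting material
5 | 1-(2-methylbut-3-en-2-yloxy)-3,5-bis(triisopropylsilyloxy)benzene | C=CC(C)(C)Oc1cc(O[Si](C(C)C)(C(C)C)C(C)C)cc(O[Si](C(C)C)(C(C)C)C(C)C)c1 | intermediate
6 | 2-(3-methylbut-2-en-1-yl)-3,5-bis(triisopropylsilyloxy)phenol | CC(C)=CCc1c(O)cc(O[Si](C(C)C)(C(C)C)C(C)C)cc1O[Si](C(C)C)(C(C)C)C(C)C | intermediate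
7 | 2',4'-dihydroxyacetophenone | CC(=O)c1ccc(O)cc1O | starting material
8 | triisopropylsilyl trifluoromethanesulfonate | CC(C)[Si](OS(=O)(=O)C(F)(F)F)(C(C)C)C(C)C | starting material
9 | 1-[2,4-bis(triisopropylsilyloxy)phenyl]ethan-1-one | CC(=O)c1ccc(O[Si](C(C)C)(C(C)C)C(C)C)cc1O[Si](C(C)C)(C(C)C)C(C)C | intermediate
10 | diisopropylsilyl bis(trifluoromethanesulfonate) | CC(C)[Si](OS(=O)(=O)C(F)(F)F)(OS(=O)(=O)C(F)(F)F)C(C)C | starting material
11 | diisopropyl[2-(3-methylbut-2-en-1-yl)-3,5-bis(triisopropylsilyloxy)phenoxy]silyl trifluoromethanesulfonate (not isolated) | CC(C)=CCc1c(O[Si](OS(=O)(=O)C(F)(F)F)(C(C)C)C(C)C)cc(O[Si](C(C)C)(C(C)C)C(C)C)cc1O[Si](C(C)C)(C(C)C)C(C)C | intermediate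
12 | {1-[2,4-bis(triisopropylsilyloxy)phenyl]ethenyloxy}diisopropyl[2-(3-methylbut-2-en-1-yl)-3,5-bis(triisopropylsilyloxy)phenoxy]silane | CC(C)=CCc1c(O[Si](OC(=C)c2ccc(O[Si](C(C)C)(C(C)C)C(C)C)cc2O[Si](C(C)C)(C(C)C)C(C)C)(C(C)C)C(C)C)cc(O[Si](C(C)C)(C(C)C)C(C)C)cc1O[Si](C(C)C)(C(C)C)C(C)C | intermediate
13 | 1-[2,4-bis(triisopropylsilyloxy)phenyl]-2-{2-[methoxy(diisopropyl)silyloxy]-3-(3-methylbut-2-en-1-yl)-4,6-bis(triisopropylsilyloxy)phenyl}ethan-1-one (not isolated) | CO[Si](Oc1c(CC=C(C)C)c(O[Si](C(C)C)(C(C)C)C(C)C)cc(O[Si](C(C)C)(C(C)C)C(C)C)c1CC(=O)c1ccc(O[Si](C(C)C)(C(C)C)C(C)C)cc1O[Si](C(C)C)(C(C)C)C(C)C)(C(C)C)C(C)C | intermediate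
14 | 1-[2,4-bis(triisopropylsilyloxy)phenyl]-2-[2-hydroxy-3-(3-methylbut-2-en-1-yl)-4,6-bis(triisopropylsilyloxy)phenyl]ethan-1-one | Oc1c(CC=C(C)C)c(O[Si](C(C)C)(C(C)C)C(C)C)cc(O[Si](C(C)C)(C(C)C)C(C)C)c1CC(=O)c1ccc(O[Si](C(C)C)(C(C)C)C(C)C)cc1O[Si](C(C)C)(C(C)C)C(C)C | intermediate
15 | iodomethane | CI | starting material
16 | 1-[2,4-bis(triisopropylsilyloxy)phenyl]-2-[2-methoxy-3-(3-methylbut-2-en-1-yl)-4,6-bis(triisopropylsilyloxy)phenyl]ethan-1-one | COc1c(CC=C(C)C)c(O[Si](C(C)C)(C(C)C)C(C)C)cc(O[Si](C(C)C)(C(C)C)C(C)C)c1CC(=O)c1ccc(O[Si](C(C)C)(C(C)C)C(C)C)cc1O[Si](C(C)C)(C(C)C)C(C)C | intermediate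
17 | glicophenone | COc1c(CC=C(C)C)c(O)cc(O)c1CC(=O)c1ccc(O)cc1O | target

**Step count and risks**
Total steps: 8. Longest linear sequence: 7 (steps 1, 2, 3, 5, 6, 7, 8 from phloroglucinol); step 4 is the one-step side branch.

Most likely to fail:

1. Step 6 (proposed new method). What may go wrong: the enol ether radical cation may lose silicon by solvolysis before ring B attacks, or the arene ring may be over-oxidised, so that the tether falls apart without C–C bond formation. Fallback with known chemistry, setting out from 6 and returning at 16 (it bypasses steps 5 to 7): the free phenol 6 is brominated at its only open ortho position (NBS, cat. iPr2NH, CH2Cl2, −78 °C) to give 2-bromo-6-(3-methylbut-2-en-1-yl)-3,5-bis(triisopropylsilyloxy)phenol F1. This is O-methylated (MeI, K2CO3, acetone) to 2-bromo-1-methoxy-6-(3-methylbut-2-en-1-yl)-3,5-bis(triisopropylsilyloxy)benzene F2. F2 is then joined to ketone 9 by palladium-catalysed ketone α-arylation (Pd(OAc)2, XPhos, K3PO4, toluene, 90 °C), which forms the same aryl–CH2 bond and should give 16 directly.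

2. Step 5. What may go wrong: double substitution at silicon by the same partner, a stalled enol silylation by the hindered aryloxysilyl triflate, or hydrolysis of the mixed silane during isolation. Fallback, setting out from 9 and returning at 12: the order of assembly at silicon is reversed and hard enolate chemistry replaces soft enolisation. The lithium enolate of 9 (LDA, THF, −78 °C) is added to an excess of dichlorodiisopropylsilane to give chloro(diisopropyl)silyl 1-[2,4-bis(triisopropylsilyloxy)phenyl]ethenyl ether F3. After removal of the excess silane in vacuo, F3 is condensed with phenol 6 (imidazole, DMAP, CH2Cl2) to give 12.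

3. Step 7. What may go wrong: competing C-methylation at the acidic ketone α-methylene, or base-induced loss or transfer of the carbonyl-activated ring-A silyl groups, while the doubly flanked phenoxide reacts slowly. Fallback, setting out from 14 and returning at 16: the base-mediated SN2 alkylation is replaced by a Mitsunobu etherification (MeOH, PPh3, DIAD, THF, 0 °C to rt). This is gated by acidity, so only the phenol and not the C–H acid is alkylated, and no base or free phenoxide is present; it makes no new compound.

**Further compounds**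
F1 | step 6 | 2-bromo-6-(3-methylbut-2-en-1-yl)-3,5-bis(triisopropylsilyloxy)phenol | Oc1c(CC=C(C)C)c(O[Si](C(C)C)(C(C)C)C(C)C)cc(O[Si](C(C)C)(C(C)C)C(C)C)c1Br
F2 | step 6 | 2-bromo-1-methoxy-6-(3-methylbut-2-en-1-yl)-3,5-bis(triisopropylsilyloxy)benzene | COc1c(CC=C(C)C)c(O[Si](C(C)C)(C(C)C)C(C)C)cc(O[Si](C(C)C)(C(C)C)C(C)C)c1Br
F3 | step 5 | chloro(diisopropyl)silyl 1-[2,4-bis(triisopropylsilyloxy)phenyl]ethenyl ether | C=C(O[Si](Cl)(C(C)C)C(C)C)c1ccc(O[Si](C(C)C)(C(C)C)C(C)C)cc1O[Si](C(C)C)(C(C)C)C(C)C
F0 | step 7 | none | none
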